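**Numbering used throughout:** 1 bromo hydroxy acetophenone (start); 2 its allyl ether; 3 C-allyl phenol; 4 allyl ether of 3; 5 di-C-allyl phenol; 6 MOM ether; 7 diprenyl methyl ketone; 8 4-hydroxybenzoic acid (start); 9 its bis-silyl derivative; 10 acid chloride; 11 1,3-diketone; 12 (3S)-hydroxy ketone (not isolated); 13 (1S,3S)-diol; 14 (2S,4S)-flavan-4-ol; 15 protected flavanone; 16 ring B phenol; 17 target.

## Analysis of the target

Compound 17 is a (2S)-flavanone: aromatic ring A is fused to a dihydropyranone ring C (O1, C2, C3, the C4 carbonyl, C4a, C8a), and C2 carries the 4-hydroxyphenyl ring B. Ring A is pentasubstituted, with the 7-hydroxyl flanked by prenyl groups at C6 and C8 and only C5 bearing hydrogen. The single stereocentre is C2, which is benzylic, bonded to the ring oxygen and β to the ketone. That position is fragile: base opens ring C by a retro-oxa-Michael reaction to an achiral hydroxychalcone, and acid can ionise the C2–O1 bond with help from the para oxygen of ring B. The two trisubstituted alkenes are the other sensitive groups, since they add a neighbouring phenol under strong acid and exclude hydrogenation and electrophilic oxidants. The difficulty is to create C2 in high enantiopurity and to close ring C without conditions that reopen it, on a ring that needs two prenyl groups ortho to one oxygen. The strategy rests on O1 being bonded to aromatic C8a on one side and to C2 on the other. Ring C can therefore be closed at C8a–O1, with the C2–O bond already fixed in an acyclic alcohol and C4 held at the alcohol level.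

## Retrosynthetic reasoning

**17 back to 15 (through 16).** No skeletal bond is cut. The two phenols are masked in 15, ring B as a silyl ether and ring A as a methoxymethyl ether, and 16 is the half-unmasked stage. The ring A oxygen sits para to a carbonyl group for much of the route, where a silyl ether would be labile to nucleophiles, and the small acetal fits between two ortho substituents. Forward, the silyl ether must fall to near-neutral fluoride and the acetal to dilute acid, with no base that could reopen ring C.

**15 back to 14.** The C4 ketone is traced to a secondary benzylic alcohol. This removes the β-alkoxy ketone from the ring-closure stage, so dehydration, retro-aldol cleavage and retro-oxa-Michael opening cannot erode C2 there. The forward oxidation has to be non-basic and spare the alkenes.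

**14 back to 13.** The C8a–O1 bond is cut. The other bond of the ring oxygen, O1–C2, lies at the stereocentre, and closing there would make or break the bond that defines C2. Cutting at the aromatic carbon leaves an aryl bromide and a free C3 hydroxyl in 13. The forward step only has to join an existing carbinol oxygen to the arene, and the second hydroxyl cannot compete because it would close a four-membered ring.

**13 back to 11 (through 12).** Both carbinol C–H bonds are traced to the carbonyl groups of a 1,3-diketone. One catalyst-controlled double reduction sets the configuration at C3 of the chain (the later C2). The configuration at C1 is irrelevant because that carbon becomes the ketone again.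

**11 back to 7 and 10.** The bond between the methylene carbon and the ring B carbonyl carbon (the later C3–C2 bond) is cut. This divides the molecule into two aromatic halves of similar size and asks only for C-acylation of a methyl ketone enolate. Acid chloride 10 comes from 8 through 9.

**7 back to 5 (through 6).** The two isopropylidene termini are cut off, leaving allyl groups. Allyl groups reach the ring by Claisen rearrangement with the CH2 on carbon, whereas a prenyl ether would deliver the reversed 1,1-dimethylallyl group. Cross-metathesis with a simple trisubstituted alkene then turns both into prenyl groups in one step, after the phenol has been masked.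

**5 back to 1 (through 4, 3 and 2).** The two aryl–CH2 bonds at C3 and C5 of the acetophenone ring (the later C8 and C6) are cut by two cycles of O-allylation and Claisen rearrangement. The para position is blocked by the acetyl group, so only the two ortho positions can accept, and the order in which they are filled does not matter. Compound 1 already has bromine at the later C8a and oxygen at the later C7.

## Alternatives that were turned down

**Alternative 1:** Rings A and C are taken apart together by cutting C4a–C8a, C5–C6 and C7–C8. In the forward key step a metal-catalysed alkyne cyclotrimerisation joins the tethered diyne A1 with the siloxyalkyne A2 to give the protected flavanone A3.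
- For: it forms three C–C bonds and two rings in one step, places every substituent of ring A through the alkyne that carries it, and fixes C2 in the acyclic tether.
- Against: A1 combines a terminal ynone, an ynol ether of a secondary benzylic alcohol and a skipped enyne. The ynone has a β-leaving group on an enolisable carbon, and the ynol ether is prone to thermal fragmentation. Nothing in the tether fixes the orientation in which A2 inserts, so the isomer with silyloxy at C6 and prenyl at C7 is expected beside A3. The prenyl alkenes can also enter ene–yne pathways at the metal, and A1 and A2 each need several steps.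
- Comparison: this alternative is stronger in convergence and in bonds formed per step. The chosen route keeps ring A intact from a commercial arene and confines its risk to one C–O coupling of a known type.

**Alternative 2:** Ring C is cut at C3–C4, with C4 as an acyl anion equivalent. In the forward key step the dithiane C–H of the aryl ether tosylate A4 is deprotonated and the carbanion displaces the primary tosylate (6-exo-tet) to give the dithioketal A5.
- For: the C–C closure is irreversible, involves no transition metal and no β-hydride problem, and delivers C4 at the ketone oxidation level.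
- Against: the O1–C2 ether of A4 must be made at the stereogenic, para-oxygenated benzylic carbon, where substitution tends towards ionisation. In A4 the C2–H is benzylic, α to oxygen and β to the tosylate, so the strong base can eliminate to an enol ether and destroy C2. The tosylate carbon is also β-branched. Unmasking A5 needs thiophilic or oxidising reagents that attack two electron-rich alkenes and an electron-rich arene. The sequence is longer than the chosen one.
- Comparison: the chosen route uses no strong base once C2 exists and reveals the ketone by one mild alcohol oxidation.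

**Alternative 3:** Ring C is cut at C2–C3. In the forward key step the racemic enol acetal A6 ionises at its acetal carbon under a chiral Brønsted acid, and the enol carbon recombines with the oxocarbenium ion (a Petasis–Ferrier-type oxygen-to-carbon shift) to give flavanone A7.
- For: it is the shortest on paper, is stereoconvergent from a racemate, creates C2 catalytically in the ring-forming step, and needs no redox change at C4.
- Against: enantiocontrol depends wholly on ion pairing with a planar, strongly stabilised and therefore long-lived cation. The exocyclic enol ether can be protonated at carbon and diverted. The same acid can add the ring A oxygen to a prenyl group and can re-ionise C2 of A7. Making the acid-labile A6 is delicate.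
- Comparison: this alternative is stronger in step economy. The chosen route offers reaction classes with close precedent at every stage and a stereocentre that meets no ionising conditions until the last step.

Key step: step 11

## Route

Assumption 1: step 2 is written for migration of the allyl group to C5; migration to C3 gives a regioisomer that converges on 5 through steps 3 and 4, so the mixture needs no separation.

Assumption 2: compound 12 is written for reduction of the less hindered C3 carbonyl first; the other order leads to the same diol 13.

Step 1
Reactants: 1 1-(2-bromo-4-hydroxyphenyl)ethanone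
Product: 2 1-[2-bromo-4-(prop-2-enyloxy)phenyl]ethanone
Conditions: allyl bromide, K2CO3, acetone, reflux
Reagents that add atoms: allyl bromide, C=CCBr
Why: Williamson ether synthesis; the phenol is acidified by the para acetyl group and is alkylated cleanly on oxygen by the primary allylic halide.

Step 2
Reactants: 2 1-[2-bromo-4-(prop-2-enyloxy)phenyl]ethanone
Product: 3 1-[2-bromo-4-hydroxy-5-(prop-2-enyl)phenyl]ethanone
Conditions: N,N-diethylaniline, 200 °C
Reagents that add atoms: none
Why: Aromatic Claisen rearrangement ([3,3]-sigmatropic shift, then tautomerisation); the para position is blocked by the acetyl group, so the allyl group can only end on an ortho carbon, and either ortho carbon serves the route.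

Step 3
Reactants: 3 1-[2-bromo-4-hydroxy-5-(prop-2-enyl)phenyl]ethanone
Product: 4 1-[2-bromo-5-(prop-2-enyl)-4-(prop-2-enyloxy)phenyl]ethanone
Conditions: allyl bromide, K2CO3, acetone, reflux
Reagents that add atoms: allyl bromide, C=CCBr
Why: Williamson ether synthesis on the ortho-substituted phenol, which remains acidic and unhindered enough for O-alkylation.

Step 4
Reactants: 4 1-[2-bromo-5-(prop-2-enyl)-4-(prop-2-enyloxy)phenyl]ethanone
Product: 5 1-[2-bromo-4-hydroxy-3,5-di(prop-2-enyl)phenyl]ethanone
Conditions: N,N-diethylaniline, 200 °C
Reagents that add atoms: none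
Why: Second aromatic Claisen rearrangement; one ortho and the para position are occupied, so the allyl group must migrate to the remaining ortho carbon next to bromine, and a shift to the occupied carbon is reversible and unproductive.

Step 5
Reactants: 5 1-[2-bromo-4-hydroxy-3,5-di(prop-2-enyl)phenyl]ethanone
Product: 6 1-[2-bromo-4-(methoxymethoxy)-3,5-di(prop-2-enyl)phenyl]ethanone
Conditions: MOMCl, iPr2NEt, CH2Cl2, 0 °C → rt
Reagents that add atoms: chloromethyl methyl ether, COCCl
Why: O-alkylation of the acidic phenol with a small, highly reactive α-chloro ether, which still reaches the oxygen between two ortho allyl groups; the acetal tolerates the amide base, the hydride transfer and the carbonate base that follow.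

Step 6
Reactants: 6 1-[2-bromo-4-(methoxymethoxy)-3,5-di(prop-2-enyl)phenyl]ethanone
Product: 7 1-[2-bromo-4-(methoxymethoxy)-3,5-bis(3-methylbut-2-enyl)phenyl]ethanone
Conditions: second-generation Grubbs catalyst RuCl2(H2IMes)(PCy3)(=CHPh) (5 mol%), 2-methylbut-2-ene (solvent), 35 °C
Reagents that add atoms: 2-methylbut-2-ene, CC=C(C)C
Why: Olefin cross-metathesis; each terminal alkene exchanges its CH2 terminus for the isopropylidene unit of the solvent alkene with loss of propene, the large excess suppresses homodimerisation, and the trisubstituted product alkenes do not react further.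

Step 7
Reactants: 8 4-hydroxybenzoic acid
Product: 9 tert-butyldimethylsilyl 4-(tert-butyldimethylsilyloxy)benzoate
Conditions: TBSCl (2.3 equiv.), imidazole, DMF, rt
Reagents that add atoms: tert-butyldimethylsilyl chloride, CC(C)(C)[Si](C)(C)Cl
Why: Imidazole-promoted silylation of both the phenol and the carboxylic acid; the silyl ester is the handle for a neutral conversion to the acid chloride.

Step 8
Reactants: 9 tert-butyldimethylsilyl 4-(tert-butyldimethylsilyloxy)benzoate
Product: 10 4-(tert-butyldimethylsilyloxy)benzoyl chloride
Conditions: (COCl)2, cat. DMF, CH2Cl2, 0 °C → rt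
Reagents that add atoms: oxalyl chloride, O=C(Cl)C(=O)Cl
Why: The chloroiminium species from DMF and oxalyl chloride converts the silyl ester directly into the acid chloride, releasing the silyl chloride and no hydrogen chloride, so the aryl silyl ether survives.

Step 9
Reactants: 7 1-[2-bromo-4-(methoxymethoxy)-3,5-bis(3-methylbut-2-enyl)phenyl]ethanone; 10 4-(tert-butyldimethylsilyloxy)benzoyl chloride
Product: 11 1-[2-bromo-4-(methoxymethoxy)-3,5-bis(3-methylbut-2-enyl)phenyl]-3-[4-(tert-butyldimethylsilyloxy)phenyl]propane-1,3-dione
Conditions: LiN(SiMe3)2 (2.2 equiv.), THF, −78 °C; then 10, −78 → 0 °C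
Reagents that add atoms: none
Why: Claisen-type C-acylation of the lithium enolate of the methyl ketone; the second equivalent of base deprotonates the diketone as it forms and stops further acylation, bromine has no ortho hydrogen so no aryne can form, and both ethers are inert to the amide base in the cold.

Step 10
Reactants: 11 1-[2-bromo-4-(methoxymethoxy)-3,5-bis(3-methylbut-2-enyl)phenyl]-3-[4-(tert-butyldimethylsilyloxy)phenyl]propane-1,3-dione
Product: 13 (1S,3S)-1-[2-bromo-4-(methoxymethoxy)-3,5-bis(3-methylbut-2-enyl)phenyl]-3-[4-(tert-butyldimethylsilyloxy)phenyl]propane-1,3-diol, via the (3S)-hydroxy ketone 12 (not isolated)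
Conditions: RuCl(p-cymene)[(S,S)-TsDPEN] (2 mol%), HCO2H/Et3N (5:2), DMF, 35 °C
Reagents that add atoms: none
Why: Noyori–Ikariya asymmetric transfer hydrogenation; hydride and proton pass through an outer-sphere six-membered transition state with the ketone aryl group against the arene ligand, which with the (S,S)-ligand should give S carbinols of aryl alkyl ketones, so both carbonyls are reduced under catalyst control to the anti diol and C3 (the later C2) is set here. Alkenes, the aryl bromide and both ethers are not touched.

Step 11
Reactants: 13 (1S,3S)-1-[2-bromo-4-(methoxymethoxy)-3,5-bis(3-methylbut-2-enyl)phenyl]-3-[4-(tert-butyldimethylsilyloxy)phenyl]propane-1,3-diol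
Product: 14 (2S,4S)-2-[4-(tert-butyldimethylsilyloxy)phenyl]-7-(methoxymethoxy)-6,8-bis(3-methylbut-2-enyl)-3,4-dihydro-2H-chromen-4-ol
Conditions: Pd(OAc)2 (5 mol%), 2-(di-tert-butylphosphino)-1,1'-binaphthyl (6 mol%), Cs2CO3 (1.5 equiv.), toluene, 70 °C
Reagents that add atoms: none
Why: Pd(OAc)2 is reduced in situ to a zerovalent palladium monophosphine complex that adds oxidatively to the C8a–Br bond; Cs2CO3 then deprotonates the palladium-bound C3 hydroxyl to give a seven-membered aryl palladium alkoxide (Pd, C8a, C4a, chain C1, C2, C3, O), and C–O reductive elimination forms C8a–O1. The closest known reaction type is the palladium-catalysed intramolecular etherification of aryl halides with secondary alcohols (Buchwald–Hartwig type), which gives 2-substituted chromans without loss of configuration at the carbinol carbon. Ring C is closed as a six-membered ring by union of the C3 oxygen with the aromatic carbon, an aryl carbon–oxygen reductive elimination and not a substitution at C2. No stereocentre is formed: C2 of 14 is C3 of 13 and keeps its S configuration because neither its C–O nor its C–H bond takes part, and C4 inherits the configuration of C1. The step needs the right hydroxyl to react, and ring size secures this, since closure through the C1 oxygen would give a four-membered benzoxete and its five-membered palladium chelate holds the C1–H bond away from the metal, so it can only return to the productive alkoxide by proton transfer. It also needs reductive elimination to outrun β-hydride elimination at the benzylic C3–H, which the bulky, electron-rich di-tert-butyl biaryl phosphine and the two ortho substituents around C8a favour by crowding the metal. Insertion of the C8 prenyl alkene is not expected, since it would have to form a four-membered ring or close in a 5-endo mode. The weak carbonate base in toluene should leave the aryl silyl ether and the MOM ether intact, and with no ketone present nothing can epimerise C2.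

Step 12
Reactants: 14 (2S,4S)-2-[4-(tert-butyldimethylsilyloxy)phenyl]-7-(methoxymethoxy)-6,8-bis(3-methylbut-2-enyl)-3,4-dihydro-2H-chromen-4-ol
Product: 15 (2S)-2-[4-(tert-butyldimethylsilyloxy)phenyl]-7-(methoxymethoxy)-6,8-bis(3-methylbut-2-enyl)-2,3-dihydrochromen-4-one
Conditions: Dess–Martin periodinane, pyridine, CH2Cl2, 0 °C → rt
Reagents that add atoms: none
Why: Dess–Martin oxidation of the secondary benzylic alcohol by ligand exchange at iodine and intramolecular proton abstraction; pyridine buffers the acetic acid so that the benzylic C–O bonds and the acetal survive, the alkenes are inert, and no base is present that could open ring C, so C2 is kept.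

Step 13
Reactants: 15 (2S)-2-[4-(tert-butyldimethylsilyloxy)phenyl]-7-(methoxymethoxy)-6,8-bis(3-methylbut-2-enyl)-2,3-dihydrochromen-4-one
Product: 16 (2S)-2-(4-hydroxyphenyl)-7-(methoxymethoxy)-6,8-bis(3-methylbut-2-enyl)-2,3-dihydrochromen-4-one
Conditions: Et3N·3HF, THF, rt
Reagents that add atoms: none
Why: Fluoride-driven cleavage of the aryl silyl ether through the strong Si–F bond; the amine hydrofluoride is close to neutral, which avoids the base-induced retro-oxa-Michael opening that would scramble C2, and it leaves the acetal and the alkenes alone.

Step 14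
Reactants: 16 (2S)-2-(4-hydroxyphenyl)-7-(methoxymethoxy)-6,8-bis(3-methylbut-2-enyl)-2,3-dihydrochromen-4-one
Product: 17 (2S)-7-hydroxy-2-(4-hydroxyphenyl)-6,8-bis(3-methylbut-2-enyl)-2,3-dihydrochromen-4-one
Conditions: HCl (0.5 M) in MeOH, rt
Reagents that add atoms: none
Why: Acid-catalysed methanolysis of the acetal; the MOM ether is twisted out of conjugation by its two ortho substituents, behaves like an alkyl acetal and should cleave in dilute acid at room temperature, the usual way of unmasking prenylated phenols, and the short, cold exposure limits addition of the new phenol to a prenyl group.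

## Compound list

1 | 1-(2-bromo-4-hydroxyphenyl)ethanone | CC(=O)c1ccc(O)cc1Br | starting material
2 | 1-[2-bromo-4-(prop-2-enyloxy)phenyl]ethanone | CC(=O)c1ccc(OCC=C)cc1Br | intermediate
3 | 1-[2-bromo-4-hydroxy-5-(prop-2-enyl)phenyl]ethanone | CC(=O)c1cc(CC=C)c(O)cc1Br | intermediate
4 | 1-[2-bromo-5-(prop-2-enyl)-4-(prop-2-enyloxy)phenyl]ethanone | CC(=O)c1cc(CC=C)c(OCC=C)cc1Br | intermediate
5 | 1-[2-bromo-4-hydroxy-3,5-di(prop-2-enyl)phenyl]ethanone | CC(=O)c1cc(CC=C)c(O)c(CC=C)c1Br | intermediate
6 | 1-[2-bromo-4-(methoxymethoxy)-3,5-di(prop-2-enyl)phenyl]ethanone | CC(=O)c1cc(CC=C)c(OCOC)c(CC=C)c1Br | intermediate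
7 | 1-[2-bromo-4-(methoxymethoxy)-3,5-bis(3-methylbut-2-enyl)phenyl]ethanone | CC(=O)c1cc(CC=C(C)C)c(OCOC)c(CC=C(C)C)c1Br | intermediate
8 | 4-hydroxybenzoic acid | O=C(O)c1ccc(O)cc1 | starting material
9 | tert-butyldimethylsilyl 4-(tert-butyldimethylsilyloxy)benzoate | CC(C)(C)[Si](C)(C)OC(=O)c1ccc(O[Si](C)(C)C(C)(C)C)cc1 | intermediate
10 | 4-(tert-butyldimethylsilyloxy)benzoyl chloride | O=C(Cl)c1ccc(O[Si](C)(C)C(C)(C)C)cc1 | intermediate
11 | 1-[2-bromo-4-(methoxymethoxy)-3,5-bis(3-methylbut-2-enyl)phenyl]-3-[4-(tert-butyldimethylsilyloxy)phenyl]propane-1,3-dione | O=C(CC(=O)c1cc(CC=C(C)C)c(OCOC)c(CC=C(C)C)c1Br)c1ccc(O[Si](C)(C)C(C)(C)C)cc1 | intermediate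
12 | (3S)-1-[2-bromo-4-(methoxymethoxy)-3,5-bis(3-methylbut-2-enyl)phenyl]-3-[4-(tert-butyldimethylsilyloxy)phenyl]-3-hydroxypropan-1-one | O[C@H](c1ccc(O[Si](C)(C)C(C)(C)C)cc1)CC(=O)c1cc(CC=C(C)C)c(OCOC)c(CC=C(C)C)c1Br | intermediate
13 | (1S,3S)-1-[2-bromo-4-(methoxymethoxy)-3,5-bis(3-methylbut-2-enyl)phenyl]-3-[4-(tert-butyldimethylsilyloxy)phenyl]propane-1,3-diol | O[C@H](c1ccc(O[Si](C)(C)C(C)(C)C)cc1)C[C@H](O)c1cc(CC=C(C)C)c(OCOC)c(CC=C(C)C)c1Br | intermediate
14 | (2S,4S)-2-[4-(tert-butyldimethylsilyloxy)phenyl]-7-(methoxymethoxy)-6,8-bis(3-methylbut-2-enyl)-3,4-dihydro-2H-chromen-4-ol | CC(C)=CCc1cc2c(c(CC=C(C)C)c1OCOC)O[C@H](c1ccc(O[Si](C)(C)C(C)(C)C)cc1)C[C@@H]2O | intermediate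
15 | (2S)-2-[4-(tert-butyldimethylsilyloxy)phenyl]-7-(methoxymethoxy)-6,8-bis(3-methylbut-2-enyl)-2,3-dihydrochromen-4-one | CC(C)=CCc1cc2c(c(CC=C(C)C)c1OCOC)O[C@H](c1ccc(O[Si](C)(C)C(C)(C)C)cc1)CC2=O | intermediate
16 | (2S)-2-(4-hydroxyphenyl)-7-(methoxymethoxy)-6,8-bis(3-methylbut-2-enyl)-2,3-dihydrochromen-4-one | CC(C)=CCc1cc2c(c(CC=C(C)C)c1OCOC)O[C@H](c1ccc(O)cc1)CC2=O | intermediate
17 | (2S)-7-hydroxy-2-(4-hydroxyphenyl)-6,8-bis(3-methylbut-2-enyl)-2,3-dihydrochromen-4-one | CC(C)=CCc1cc2c(c(CC=C(C)C)c1O)O[C@H](c1ccc(O)cc1)CC2=O | target

## Step count and least certain steps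

Total: 14 steps. Longest linear sequence: 12 steps (steps 1 to 6 and 9 to 14); steps 7 and 8 prepare acid chloride 10.

**Step 11 (key step).**
- Most likely failure: β-hydride elimination from the palladium alkoxide, which oxidises a benzylic carbinol and replaces bromine by hydrogen.
- Other risks: slow oxidative addition into the doubly ortho-substituted, electron-rich C–Br bond, and transfer oxidation of the C4 alcohol by aryl palladium species, which would expose a flavanone to carbonate.
- Fallback: the metal and the mechanism are changed to a copper-catalysed Ullmann-type etherification (copper iodide CuI, 3,4,7,8-tetramethyl-1,10-phenanthroline, Cs2CO3, toluene, 110 °C). It sets out from 13 and returns at 14. Copper alkoxides are far less prone to β-hydride loss, and ring size still selects the C3 oxygen.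

**Step 10.**
- Most likely failure: incomplete reduction of the hindered C1 carbonyl, loss of water from 12 followed by conjugate reduction, or catalyst inhibition by the chelating diketonate.
- If only the C1 carbonyl remains, a simple hydride reduction completes the diol, because the C1 configuration is immaterial.
- Fallback: an asymmetric aldol sets C3 instead. It sets out from 7, whose boron enolate is formed with the enantiomer of chlorodiisopinocampheylborane Ipc2BCl that leads to the 3S adduct and Et3N. The enolate adds to 4-(tert-butyldimethylsilyloxy)benzaldehyde F1 to give 12. Anti-selective Evans–Saksena reduction with Me4NBH(OAc)3 then delivers hydride internally from the C3 alkoxyborohydride, and the route is rejoined at 13.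

**Step 9.**
- Most likely failure: O-acylation of the hindered enolate, or consumption of 10 by the amide base.
- Fallback: the C–C bond is made at the aldehyde oxidation level. It sets out from 7: the lithium enolate (LiN(iPr)2, THF, −78 °C) adds to aldehyde F1 to give the racemic hydroxy ketone F2. Dess–Martin oxidation of F2 gives 11, where the route is rejoined.

**Step 14.**
- Most likely failure: acid-promoted addition of the liberated C7 hydroxyl across a neighbouring prenyl double bond, addition of HCl or methanol to the alkenes, or partial epimerisation at C2 by reversible ring opening.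
- Fallback: the acetal is replaced by a silyl ether so that no acid is needed at the end. It sets out from 5 and follows the same sequence with the silyl analogues:
  - silylation (TBSCl, imidazole, DMF) gives the silyl ether F3;
  - cross-metathesis as in step 6 gives the diprenyl ketone F4;
  - acylation with 10 as in step 9 gives the diketone F5;
  - transfer hydrogenation as in step 10 gives the diol F6;
  - cyclisation as in step 11 gives the flavan-4-ol F7;
  - oxidation as in step 12 gives the bis-silyl flavanone F8;
  - Et3N·3HF removes both silyl groups from F8 and the route is rejoined at 17.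

## Further compounds

F0 | step 11 | none | none
F1 | step 10 | 4-(tert-butyldimethylsilyloxy)benzaldehyde | O=Cc1ccc(O[Si](C)(C)C(C)(C)C)cc1
F2 | step 9 | racemic 1-[2-bromo-4-(methoxymethoxy)-3,5-bis(3-methylbut-2-enyl)phenyl]-3-[4-(tert-butyldimethylsilyloxy)phenyl]-3-hydroxypropan-1-one | OC(CC(=O)c1cc(CC=C(C)C)c(OCOC)c(CC=C(C)C)c1Br)c1ccc(O[Si](C)(C)C(C)(C)C)cc1
F3 | step 14 | 1-[2-bromo-4-(tert-butyldimethylsilyloxy)-3,5-di(prop-2-enyl)phenyl]ethanone | CC(=O)c1cc(CC=C)c(O[Si](C)(C)C(C)(C)C)c(CC=C)c1Br
F4 | step 14 | 1-[2-bromo-4-(tert-butyldimethylsilyloxy)-3,5-bis(3-methylbut-2-enyl)phenyl]ethanone | CC(=O)c1cc(CC=C(C)C)c(O[Si](C)(C)C(C)(C)C)c(CC=C(C)C)c1Br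
F5 | step 14 | 1-[2-bromo-4-(tert-butyldimethylsilyloxy)-3,5-bis(3-methylbut-2-enyl)phenyl]-3-[4-(tert-butyldimethylsilyloxy)phenyl]propane-1,3-dione | O=C(CC(=O)c1cc(CC=C(C)C)c(O[Si](C)(C)C(C)(C)C)c(CC=C(C)C)c1Br)c1ccc(O[Si](C)(C)C(C)(C)C)cc1
F6 | step 14 | (1S,3S)-1-[2-bromo-4-(tert-butyldimethylsilyloxy)-3,5-bis(3-methylbut-2-enyl)phenyl]-3-[4-(tert-butyldimethylsilyloxy)phenyl]propane-1,3-diol | O[C@H](c1ccc(O[Si](C)(C)C(C)(C)C)cc1)C[C@H](O)c1cc(CC=C(C)C)c(O[Si](C)(C)C(C)(C)C)c(CC=C(C)C)c1Br
F7 | step 14 | (2S,4S)-7-(tert-butyldimethylsilyloxy)-2-[4-(tert-butyldimethylsilyloxy)phenyl]-6,8-bis(3-methylbut-2-enyl)-3,4-dihydro-2H-chromen-4-ol | CC(C)=CCc1cc2c(c(CC=C(C)C)c1O[Si](C)(C)C(C)(C)C)O[C@H](c1ccc(O[Si](C)(C)C(C)(C)C)cc1)C[C@@H]2O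
F8 | step 14 | (2S)-7-(tert-butyldimethylsilyloxy)-2-[4-(tert-butyldimethylsilyloxy)phenyl]-6,8-bis(3-methylbut-2-enyl)-2,3-dihydrochromen-4-one | CC(C)=CCc1cc2c(c(CC=C(C)C)c1O[Si](C)(C)C(C)(C)C)O[C@H](c1ccc(O[Si](C)(C)C(C)(C)C)cc1)CC2=O
A1 | alternative 1 | (5S)-5-[4-(tert-butyldimethylsilyloxy)phenyl]-5-(5-methylhex-4-en-1-ynyloxy)pent-1-yn-3-one | C#CC(=O)C[C@@H](c1ccc(O[Si](C)(C)C(C)(C)C)cc1)OC#CCC=C(C)C
A2 | alternative 1 | triisopropyl(5-methylhex-4-en-1-ynyloxy)silane | CC(C)=CCC#CO[Si](C(C)C)(C(C)C)C(C)C
A3 | alternative 1 | (2S)-2-[4-(tert-butyldimethylsilyloxy)phenyl]-6,8-bis(3-methylbut-2-enyl)-7-(triisopropylsilyloxy)-2,3-dihydrochromen-4-one | CC(C)=CCc1cc2c(c(CC=C(C)C)c1O[Si](C(C)C)(C(C)C)C(C)C)O[C@H](c1ccc(O[Si](C)(C)C(C)(C)C)cc1)CC2=O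
A4 | alternative 2 | (2R)-2-[4-(tert-butyldimethylsilyloxy)phenyl]-2-[2-(1,3-dithian-2-yl)-5-(methoxymethoxy)-4,6-bis(3-methylbut-2-enyl)phenoxy]ethyl 4-methylbenzenesulfonate | Cc1ccc(cc1)S(=O)(=O)OC[C@H](Oc1c(CC=C(C)C)c(OCOC)c(CC=C(C)C)cc1C1SCCCS1)c1ccc(O[Si](C)(C)C(C)(C)C)cc1
A5 | alternative 2 | (2S)-2-[4-(tert-butyldimethylsilyloxy)phenyl]-7-(methoxymethoxy)-6,8-bis(3-methylbut-2-enyl)spiro[chromane-4,2'-[1,3]dithiane] | CC(C)=CCc1cc2c(c(CC=C(C)C)c1OCOC)O[C@H](c1ccc(O[Si](C)(C)C(C)(C)C)cc1)CC21SCCCS1
A6 | alternative 3 | racemic 7-(tert-butyldimethylsilyloxy)-2-[4-(tert-butyldimethylsilyloxy)phenyl]-4-methylidene-6,8-bis(3-methylbut-2-enyl)-4H-1,3-benzodioxine | C=C1OC(c2ccc(O[Si](C)(C)C(C)(C)C)cc2)Oc2c1cc(CC=C(C)C)c(O[Si](C)(C)C(C)(C)C)c2CC=C(C)C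
A7 | alternative 3 | (2S)-7-(tert-butyldimethylsilyloxy)-2-[4-(tert-butyldimethylsilyloxy)phenyl]-6,8-bis(3-methylbut-2-enyl)-2,3-dihydrochromen-4-one | CC(C)=CCc1cc2c(c(CC=C(C)C)c1O[Si](C)(C)C(C)(C)C)O[C@H](c1ccc(O[Si](C)(C)C(C)(C)C)cc1)CC2=O
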